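**Retrosynthetic overview**

1. The target is a 20-membered macrocyclic bis(bibenzyl) with four purchased benzene rings: A (3-hydroxy-4-aryloxyphenyl), B (meta-phenylene), C (para-phenylene) and D (4-hydroxy-3-aryloxyphenyl). The macrocycle is the only ring the route forms, and it is closed last.
2. Key disconnection: the ArCH2–CH2Ar bond between rings A and D. Both carbons are carried as formyl groups, and an intramolecular McMurry coupling closes the ring as a stilbene. One hydrogenation then saturates the C=C bond and removes both benzyl ethers.
3. Enabling feature: both carbons of that bond are benzylic, so each can be an aryl aldehyde carbon, on ring A para to the A–O–B ether oxygen and on ring D para to the phenol oxygen. The two diaryl ether oxygens and the flexible B–CH2CH2–C bridge act as hinges that let the two formyl carbons meet in a 20-membered ring.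
4. The open-chain dialdehyde is cut at the B–C bridge (Heck coupling, then C=C-selective hydrogenation) into two diaryl ether aldehydes.
5. The A–O–B ether comes from SNAr, where the ring-A formyl group activates a para fluoride. The C–O–D ether comes from Chan–Lam arylation, because that oxygen is meta to the formyl group.

Key step: step 6

Remark: the target has no stereocentre. The alkene formed in step 6 may be an E/Z mixture; this is immaterial because step 7 saturates it.

**Route**

Step 1
Reactants: 1 4-fluoro-3-hydroxybenzaldehyde
Product: 2 3-(benzyloxy)-4-fluorobenzaldehyde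
Conditions: BnBr, K2CO3, DMF, rt
Reagents that add atoms: benzyl bromide, BrCc1ccccc1
Why: Williamson O-alkylation of the phenoxide with a benzylic bromide is fast at room temperature, well below the temperature at which the phenoxide could displace the activated fluoride of a second molecule.

Step 2
Reactants: 2 3-(benzyloxy)-4-fluorobenzaldehyde; 3 3-iodophenol
Product: 4 3-(benzyloxy)-4-(3-iodophenoxy)benzaldehyde
Conditions: K2CO3, DMF, 110 °C
Reagents that add atoms: none
Why: Nucleophilic aromatic substitution (SNAr) should proceed because the fluoride of 2 is para to the formyl group, which stabilises the Meisenheimer intermediate, while the aryl iodide of 3 is inert without a transition metal.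

Step 3
Reactants: 5 4-(benzyloxy)-3-hydroxybenzaldehyde; 6 (4-vinylphenyl)boronic acid
Product: 7 4-(benzyloxy)-3-(4-vinylphenoxy)benzaldehyde
Conditions: Cu(OAc)2 (2 equiv), pyridine, 4 Å MS, CH2Cl2, air, rt
Reagents that add atoms: none
Why: Chan–Lam oxidative O-arylation couples the phenol with the arylboronic acid at room temperature without touching the aldehyde, the benzyl ether or the styrene, and it places the aryloxy group meta to the formyl group, where SNAr is not possible.

Step 4
Reactants: 4 3-(benzyloxy)-4-(3-iodophenoxy)benzaldehyde; 7 4-(benzyloxy)-3-(4-vinylphenoxy)benzaldehyde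
Product: 8 (E)-stilbene dialdehyde, 3-(benzyloxy)-4-{3-[(E)-2-{4-[2-(benzyloxy)-5-formylphenoxy]phenyl}ethenyl]phenoxy}benzaldehyde
Conditions: Pd(OAc)2 (5 mol%), P(o-tol)3 (10 mol%), Et3N, DMF, 100 °C
Reagents that add atoms: none
Why: Mizoroki–Heck reaction, in which oxidative addition into the C–I bond of 4, syn-carbopalladation at the terminal carbon of styrene 7 and syn-β-hydride elimination should give the (E)-stilbene, with both aldehydes and both benzyl ethers as spectators.

Step 5
Reactants: 8 (E)-stilbene dialdehyde
Product: 9 bibenzyl dialdehyde, 3-(benzyloxy)-4-{3-[2-{4-[2-(benzyloxy)-5-formylphenoxy]phenyl}ethyl]phenoxy}benzaldehyde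
Conditions: H2 (1 atm), 10% Pd/C, Ph2S (cat.), EtOAc, rt
Reagents that add atoms: none
Why: Heterogeneous hydrogenation over diphenyl sulfide-poisoned Pd/C is a known way to saturate C=C bonds while leaving aromatic aldehydes and benzyl ethers intact, so only the stilbene bridge should be reduced.

Step 6
Reactants: 9 bibenzyl dialdehyde
Product: 11 macrocyclic stilbene bis(benzyl ether), via titanium pinacolate 10 (not isolated)
Conditions: TiCl4, Zn, pyridine, THF, reflux; 9 added by syringe pump (high dilution), then continued reflux
Reagents that add atoms: none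
Why: Low-valent titanium transfers one electron to each formyl group, the two titanium-bound ketyl radicals couple carbon to carbon to give the cyclic pinacolate 10, and this is deoxygenated at reflux to the alkene (McMurry reaction). The closest known reaction type is the intramolecular McMurry coupling of aromatic dialdehydes, a standard way to close stilbene-bridged cyclophanes and bis(bibenzyl)-type macrocycles. The ring closed is the 20-membered macrocycle, by end-to-end coupling of the ring-A and ring-D formyl carbons, with all four arenes, both diaryl ethers and the B–C bibenzyl already in place. No stereocentre is formed, and the geometry of the new alkene does not matter because step 7 saturates it. The step needs cyclisation to outrun intermolecular coupling, which is secured by slow addition into excess titanium reagent and by the bent diaryl ether hinges and the flexible B–CH2CH2–C tether, which let the two ends meet without strain. It also needs chemoselectivity, and the two formyl groups are the only functions in 9 that low-valent titanium reduces, the aryl benzyl ethers and diaryl ethers being inert.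

Step 7
Reactants: 11 macrocyclic stilbene bis(benzyl ether)
Product: 13 target macrocyclic bis(bibenzyl) diphenol, via saturated dibenzyl ether 12 (not isolated)
Conditions: H2 (1 atm), 10% Pd/C, EtOAc–MeOH, rt
Reagents that add atoms: none
Why: Catalytic hydrogenation over unpoisoned Pd/C should first saturate the stilbene C=C bond and then cleave both aryl benzyl ethers by hydrogenolysis, while the diaryl ethers and the arenes are stable under these conditions.

**Compound list**

1 | 4-fluoro-3-hydroxybenzaldehyde | O=Cc1ccc(F)c(O)c1 | starting material
2 | 3-(benzyloxy)-4-fluorobenzaldehyde | O=Cc1ccc(F)c(OCc2ccccc2)c1 | intermediate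
3 | 3-iodophenol | Oc1cccc(I)c1 | starting material
4 | 3-(benzyloxy)-4-(3-iodophenoxy)benzaldehyde | O=Cc1ccc(Oc2cccc(I)c2)c(OCc2ccccc2)c1 | intermediate
5 | 4-(benzyloxy)-3-hydroxybenzaldehyde | O=Cc1ccc(OCc2ccccc2)c(O)c1 | starting material
6 | (4-vinylphenyl)boronic acid | C=Cc1ccc(B(O)O)cc1 | starting material
7 | 4-(benzyloxy)-3-(4-vinylphenoxy)benzaldehyde | O=Cc1ccc(OCc2ccccc2)c(Oc2ccc(C=C)cc2)c1 | intermediate
8 | (E)-stilbene dialdehyde, 3-(benzyloxy)-4-{3-[(E)-2-{4-[2-(benzyloxy)-5-formylphenoxy]phenyl}ethenyl]phenoxy}benzaldehyde | O=Cc1ccc(Oc2cccc(/C=C/c3ccc(Oc4cc(C=O)ccc4OCc4ccccc4)cc3)c2)c(OCc2ccccc2)c1 | intermediate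
9 | bibenzyl dialdehyde, 3-(benzyloxy)-4-{3-[2-{4-[2-(benzyloxy)-5-formylphenoxy]phenyl}ethyl]phenoxy}benzaldehyde | O=Cc1ccc(Oc2cccc(CCc3ccc(Oc4cc(C=O)ccc4OCc4ccccc4)cc3)c2)c(OCc2ccccc2)c1 | intermediate
10 | titanium-bound macrocyclic pinacolate between the ring-A and ring-D benzylic carbons (drawn as the free 1,2-diol; diastereomer mixture, configuration left open) | C(c1ccccc1)Oc1cc2ccc1Oc1cccc(c1)CCc1ccc(cc1)Oc1cc(ccc1OCc1ccccc1)C(O)C2O | intermediate (not isolated)
11 | macrocyclic stilbene bis(benzyl ether), 20-membered ring with CH=CH between rings A and D (E/Z mixture, geometry left open) | C(c1ccccc1)Oc1cc2ccc1Oc1cccc(c1)CCc1ccc(cc1)Oc1cc(ccc1OCc1ccccc1)C=C2 | intermediate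
12 | macrocyclic bis(bibenzyl) bis(benzyl ether) | C(c1ccccc1)Oc1cc2ccc1Oc1cccc(c1)CCc1ccc(cc1)Oc1cc(ccc1OCc1ccccc1)CC2 | intermediate (not isolated)
13 | macrocyclic bis(bibenzyl) diphenol (CNP0329842.0) | Oc1cc2ccc1Oc1cccc(c1)CCc1ccc(cc1)Oc1cc(ccc1O)CC2 | target

**Summary**

Total step count: 7. Longest linear sequence: 6 (steps 1, 2, 4, 5, 6, 7); step 3 is a one-step side branch that joins at step 4.

**Steps most likely to fail**

1. Step 6 (McMurry macrocyclisation). What may go wrong: intermolecular carbonyl coupling to open-chain oligomers or the cyclic dimer competes with ring closure; the formyl groups may be reduced to hydroxymethyl or methyl groups; deoxygenation may stop at the pinacolate. Fallback, setting out from 9 and returning at 11: double Wittig methylenation of 9 (MePPh3Br, KOtBu, THF, 0 °C to rt) should give the bis-styrene F1. Ring-closing metathesis of F1 (Grubbs second-generation catalyst, dilute CH2Cl2, reflux, ethylene swept out) then forms the same ring-A/ring-D bond as the stilbene 11, which continues into step 7.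

2. Step 5 (C=C-selective hydrogenation). What may go wrong: over-reduction of the formyl groups, premature hydrogenolysis of the benzyl ethers, or, with too much catalyst poison, incomplete saturation of the stilbene. Fallback, setting out from 7 (with 4) and returning at 9, so that steps 4 and 5 are both bypassed. The aldehyde of 7 is masked as the dimethyl acetal F2 (HC(OMe)3, cat. PPTS, MeOH). Anti-Markovnikov hydroboration of the styrene with 9-BBN (THF, rt) gives the B-alkyl-9-BBN F3, which is used in solution. B-alkyl Suzuki–Miyaura coupling of F3 with iodide 4 (PdCl2(dppf), aq. K3PO4, THF–DMF, 60 °C) should give the saturated mono-acetal F4. Work-up with dilute aqueous HCl in THF releases the second formyl group and delivers 9.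

3. Step 3 (Chan–Lam O-arylation). What may go wrong: slow coupling of the ortho-alkoxy, electron-poor phenol, so that protodeboronation, oxidative homocoupling or hydroxylation of the boronic acid and copper-induced loss of the styrene dominate. Fallback, setting out from 5 and returning at 7: Ullmann-type coupling of 5 with 1-bromo-4-iodobenzene at the C–I bond (CuI, N,N-dimethylglycine, Cs2CO3, dioxane, 90 °C) should give the bromo diaryl ether F5. Suzuki–Miyaura vinylation of F5 with potassium vinyltrifluoroborate (PdCl2(dppf), Cs2CO3, THF–H2O, 80 °C) then gives 7.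

**Further compounds**

F1 | step 6 | bis-styrene, 2-(benzyloxy)-1-{3-[2-{4-[2-(benzyloxy)-5-vinylphenoxy]phenyl}ethyl]phenoxy}-4-vinylbenzene | C=Cc1ccc(Oc2cccc(CCc3ccc(Oc4cc(C=C)ccc4OCc4ccccc4)cc3)c2)c(OCc2ccccc2)c1
F2 | step 5 | dimethyl acetal of 7, 1-(benzyloxy)-4-(dimethoxymethyl)-2-(4-vinylphenoxy)benzene | COC(OC)c1ccc(OCc2ccccc2)c(Oc2ccc(C=C)cc2)c1
F3 | step 5 | B-alkyl-9-BBN, 9-{2-[4-(2-(benzyloxy)-5-(dimethoxymethyl)phenoxy)phenyl]ethyl}-9-borabicyclo[3.3.1]nonane | COC(OC)c1ccc(OCc2ccccc2)c(Oc2ccc(CCB3C4CCCC3CCC4)cc2)c1
F4 | step 5 | mono-dimethyl acetal of 9 (acetal on ring D, free formyl group on ring A) | O=Cc1ccc(Oc2cccc(CCc3ccc(Oc4cc(C(OC)OC)ccc4OCc4ccccc4)cc3)c2)c(OCc2ccccc2)c1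
F5 | step 3 | 4-(benzyloxy)-3-(4-bromophenoxy)benzaldehyde | O=Cc1ccc(OCc2ccccc2)c(Oc2ccc(Br)cc2)c1
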